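## Retrosynthetic overview
1. The vinyl carbinol comes from an α‑hydroxy aldehyde by Wittig methylenation. The C6 carbinol comes from a C6 ketone and MeMgBr by equatorial attack.
2. C3–Br comes from SN2 (Appel) on the axial C3α‑alcohol, itself made from the C3 ketone with L‑Selectride. The homoprenyl arm comes from a lactol and the isopropylidene ylide.
3. The C1 side chain and the C6 oxygen come from an alkylative 1,2‑carbonyl transposition: enol triflate, B‑alkyl Suzuki coupling with a Sharpless‑derived alkene, then α‑face hydroboration on a rigid trans‑fused template.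
4. The template comes from ketoreductase desymmetrisation of a prochiral 2,2‑disubstituted cyclohexane‑1,3‑dione, made from 2‑methylcyclohexane‑1,3‑dione and acrolein.
5. Rings: the carbocycle is bought in with compound 1. A temporary oxane ring is closed in step 4 and reopened in steps 13–14.

Convention: the carbocycle is numbered as in the target. C1 is the CH bearing the side chain, C2 the quaternary carbon, C3 the CHBr carbon and C6 the carbinol carbon. β is the face of the C2 methyl group and α is the opposite face.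

Assumption: the ketoreductase of step 3 is picked by screening a commercial (S)‑selective KRED panel for the (2R,3S)‑ketol; any (2S,3S) diastereomer is separable by chromatography.

## Route

Step 1
Reactants: 1 2‑methylcyclohexane‑1,3‑dione; 2 acrolein
Product: 3 3‑(1‑methyl‑2,6‑dioxocyclohexyl)propanal
Conditions: H2O, rt, 16 h
Reagents that add atoms: none
Why: Michael addition of the acidic 2‑alkyl‑1,3‑dione to acrolein in water gives clean C‑alkylation and builds the still prochiral quaternary carbon.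

Step 2
Reactants: 3 3‑(1‑methyl‑2,6‑dioxocyclohexyl)propanal
Product: 4 2‑(3,3‑dimethoxypropyl)‑2‑methylcyclohexane‑1,3‑dione
Conditions: HC(OMe)3, p‑TsOH·H2O (2 mol %), MeOH, 0 °C → rt
Reagents that add atoms: trimethyl orthoformate, COC(OC)OC
Why: Chemoselective acetalisation works because the unhindered aldehyde reacts far faster than the two neopentyl ketones, and it masks the aldehyde from the reductase and from intramolecular aldolisation.

Step 3
Reactants: 4 2‑(3,3‑dimethoxypropyl)‑2‑methylcyclohexane‑1,3‑dione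
Product: 5 (2R,3S)‑2‑(3,3‑dimethoxypropyl)‑3‑hydroxy‑2‑methylcyclohexan‑1‑one
Conditions: ketoreductase (KRED, NADPH‑dependent, (S)‑selective), NADP+ (cat.), i‑PrOH (10 % v/v), DMSO (5 %), KPi buffer pH 7, 30 °C
Reagents that add atoms: none
Why: In this enzymatic desymmetrising carbonyl reduction the ketoreductase reduces one enantiotopic C=O on one face, setting C2 (quaternary) and C3 (β‑OH, cis to methyl, trans to the arm) together with the 13β‑methyl/17β‑hydroxy topology familiar from secodione bioreductions.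

Step 4
Reactants: 5 (2R,3S)‑ketol
Product: 6 (2R,4aR,8aS)‑2‑methoxy‑4a‑methyloctahydro‑5H‑chromen‑5‑one
Conditions: PPTS (5 mol %), 5 Å MS, CH2Cl2, rt
Reagents that add atoms: none
Why: In this acid‑catalysed transacetalisation the trans‑diequatorial C3β‑OH and C2α‑arm close a trans‑fused 2‑methoxyoxane, which protects OH and aldehyde at once and locks the C2 methyl group axial (the axial‑OMe anomer is drawn and this centre is erased in step 13).

Step 5
Reactants: 6 bicyclic keto acetal
Product: 8 C1=C6 enol triflate of 6, via potassium enolate 7 (not isolated)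
Conditions: KHMDS, THF, −78 °C; PhNTf2, −78 → 0 °C
Reagents that add atoms: N‑phenylbis(trifluoromethanesulfonimide), O=S(=O)(N(c1ccccc1)S(=O)(=O)C(F)(F)F)C(F)(F)F
Why: Enolate O‑triflation is regiochemically unambiguous because C2 is quaternary, so deprotonation can only occur towards C6.

Step 6
Reactants: 9 2‑methylprop‑2‑en‑1‑ol
Product: 10 (R)‑2‑methylglycidol
Conditions: Ti(OiPr)4 (5 mol %), D‑(−)‑DIPT (6 mol %), cumene hydroperoxide, 3 Å MS, CH2Cl2, −20 °C
Reagents that add atoms: cumene hydroperoxide, CC(C)(OO)c1ccccc1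
Why: Catalytic Katsuki–Sharpless asymmetric epoxidation of the achiral allylic alcohol sets the future side‑chain tertiary C–O stereocentre, and the D‑(−)‑tartrate gives the (R)‑epoxy alcohol.

Step 7
Reactants: 10 (R)‑2‑methylglycidol
Product: 11 (S)‑tert‑butyl[(2‑methyloxiran‑2‑yl)methoxy]diphenylsilane
Conditions: TBDPSCl, imidazole, CH2Cl2, 0 °C → rt
Reagents that add atoms: tert‑butyldiphenylsilyl chloride, CC(C)(C)[Si](Cl)(c1ccccc1)c1ccccc1
Why: Silylation of the primary alcohol gives an acid‑ and base‑robust, non‑volatile ether; the descriptor changes only through CIP priorities.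

Step 8
Reactants: 11 TBDPS glycidyl ether
Product: 13 (S)‑1‑(tert‑butyldiphenylsilyloxy)‑2‑methylbut‑3‑en‑2‑ol, via sulfonium betaine 12 (not isolated)
Conditions: Me3SI (3 equiv), n‑BuLi (2.9 equiv), THF, −10 °C → rt
Reagents that add atoms: trimethylsulfonium iodide, C[S+](C)C.[I-]
Why: In this one‑carbon epoxide homologation, dimethylsulfonium methylide opens the CH2 terminus by SN2 and a second ylide equivalent induces β‑elimination of Me2S, giving the vinyl carbinol without touching the stereocentre.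

Step 9
Reactants: 13 tertiary allylic alcohol
Product: 14 (S)‑2‑(tert‑butyldimethylsilyloxy)‑1‑(tert‑butyldiphenylsilyloxy)‑2‑methylbut‑3‑ene
Conditions: TBSOTf, 2,6‑lutidine, CH2Cl2, 0 °C
Reagents that add atoms: tert‑butyldimethylsilyl triflate, CC(C)(C)[Si](C)(C)OS(=O)(=O)C(F)(F)F
Why: The silyl triflate silylates the hindered tertiary alcohol, giving an ether that survives boranes, base, mild acid, hydrides and the later bromination.

Step 10
Reactants: 8 enol triflate; 14 bis‑silyl alkene
Product: 16 C1‑alkylated C1=C6 cyclohexene on the oxane template, via B‑alkyl‑9‑BBN 15 (not isolated)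
Conditions: 14, 9‑BBN‑H, THF, rt → 50 °C; then 8, Pd(dppf)Cl2·CH2Cl2 (5 mol %), AsPh3 (10 mol %), Cs2CO3, H2O, DMF, 50 °C
Reagents that add atoms: none
Why: Anti‑Markovnikov hydroboration followed by B‑alkyl Suzuki–Miyaura coupling forms the C1–C1′ bond at the hindered vinyl triflate and brings in the pre‑set side‑chain stereocentre.

Step 11
Reactants: 16 trisubstituted alkene
Product: 18 C6α‑alcohol bearing C1α‑H, via C6 alkylborane 17 (not isolated)
Conditions: BH3·THF (3 equiv), THF, 0 °C → rt; then 3 M NaOH, 30 % H2O2, 0 °C → rt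
Reagents that add atoms: hydrogen peroxide, OO
Why: In this hydroboration–oxidation boron goes to the less hindered C6 and syn addition occurs from the α face, opposite the axial angular methyl of the rigid trans‑fused bicycle, which sets C1 (H α, side chain β‑equatorial) and gives the C6α‑OH.

Step 12
Reactants: 18 C6α‑alcohol
Product: 19 C6α‑PMB ether
Conditions: NaH, PMBCl, TBAI (cat.), DMF, 0 °C → rt
Reagents that add atoms: 4‑methoxybenzyl chloride, COc1ccc(CCl)cc1
Why: Williamson etherification masks C6–OH with a group that is orthogonal to the silyl ethers and stable to acid hydrolysis, ylide, oxidant, hydride and Appel conditions.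

Step 13
Reactants: 19 PMB ether
Product: 20 lactol (anomeric mixture)
Conditions: AcOH/THF/H2O 3:1:1, 40 °C
Reagents that add atoms: water, O
Why: Mild hydrolysis of the 2‑deoxyglycoside‑type methyl acetal frees the lactol while the PMB, TBDPS and tertiary TBS ethers survive.

Step 14
Reactants: 20 lactol
Product: 22 C2α‑homoprenyl C3β‑alcohol, via open hydroxy aldehyde 21 (not isolated)
Conditions: i‑PrPPh3I (4 equiv), n‑BuLi (3.8 equiv), THF, 0 °C; then 20, 0 °C → rt
Reagents that add atoms: isopropyltriphenylphosphonium iodide, CC(C)[P+](c1ccccc1)(c1ccccc1)c1ccccc1.[I-]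
Why: Wittig olefination of the lactol through its unhindered open aldehyde completes the 4‑methylpent‑3‑enyl arm and releases the equatorial C3β‑OH.

Step 15
Reactants: 22 C3β‑alcohol
Product: 23 C3 ketone
Conditions: Dess–Martin periodinane, CH2Cl2, rt
Reagents that add atoms: none
Why: Dess–Martin oxidation removes the temporary C3 stereocentre under neutral conditions that leave the alkene and all ethers intact.

Step 16
Reactants: 23 C3 ketone
Product: 24 C3α (axial) alcohol
Conditions: L‑Selectride, THF, −78 °C; H2O quench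
Reagents that add atoms: none
Why: In this substrate‑controlled ketone reduction the ring is locked by three equatorial groups, so the bulky borohydride attacks along the equatorial trajectory and gives the axial α‑alcohol, as with 4,4‑disubstituted 3‑keto terpenoids.

Step 17
Reactants: 24 C3α‑alcohol
Product: 26 C3β (equatorial) bromide, via alkoxyphosphonium bromide 25 (not isolated)
Conditions: CBr4, PPh3, 2,6‑lutidine (0.2 equiv), toluene, 0 → 60 °C
Reagents that add atoms: carbon tetrabromide, BrC(Br)(Br)Br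
Why: In the Appel reaction bromide displaces the axial oxyphosphonium group by SN2 with inversion to give the equatorial β‑bromide of the target; no free tertiary alcohol is present and the C6 oxygen lies on the wrong face to participate.

Step 18
Reactants: 26 bromide
Product: 27 C3β‑bromo C6α‑alcohol
Conditions: DDQ, CH2Cl2/pH 7 buffer 10:1, 0 °C → rt
Reagents that add atoms: none
Why: Oxidative PMB cleavage is neutral and spares the trisubstituted alkene, the bromide and both silyl ethers.

Step 19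
Reactants: 27 bromo alcohol
Product: 28 C3β‑bromo C6 ketone
Conditions: Dess–Martin periodinane, CH2Cl2, 0 °C → rt
Reagents that add atoms: none
Why: Dess–Martin oxidation is non‑basic, so the kinetically set C1 centre is not epimerised and the γ‑bromide is not displaced.

Step 20
Reactants: 28 bromo ketone
Product: 29 C6 tertiary alcohol (β‑OH axial, α‑CH3 equatorial), bis‑silyl ether
Conditions: MeMgBr (3 equiv), LaCl3·2LiCl (30 mol %), THF, −40 → 0 °C
Reagents that add atoms: methylmagnesium bromide, C[Mg]Br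
Why: In this lanthanide‑assisted Grignard 1,2‑addition the axial (β) trajectory is blocked by the syn‑axial C2 methyl, so methyl enters equatorially and sets C6 with axial β‑OH, cis to the side chain, while enolisation is suppressed.

Step 21
Reactants: 29 bis‑silyl ether
Product: 30 triol
Conditions: TBAF (5 equiv), THF, rt → 45 °C
Reagents that add atoms: none
Why: Fluoride desilylation removes both silyl groups, and the equatorial neopentyl bromide has no antiperiplanar hydrogen and no trans‑disposed alkoxide that could attack it.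

Step 22
Reactants: 30 triol
Product: 31 α‑hydroxy aldehyde
Conditions: SO3·pyridine, DMSO, Et3N, CH2Cl2, 0 °C
Reagents that add atoms: none
Why: Parikh–Doering oxidation touches only the single primary alcohol, does not cleave the 1,2‑diol, and gives an aldehyde whose α‑carbon is quaternary and so cannot epimerise.

Step 23
Reactants: 31 α‑hydroxy aldehyde
Product: 32 target
Conditions: MePPh3Br (6 equiv), KOtBu (5.5 equiv), THF, 0 °C → rt
Reagents that add atoms: methyltriphenylphosphonium bromide, C[P+](c1ccccc1)(c1ccccc1)c1ccccc1.[Br-]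
Why: Wittig methylenation with excess ylide (which also covers the two OH groups) converts CHO into the vinyl group and completes the (S)‑tertiary allylic alcohol without touching any stereocentre.

## Compound list
1 | 2‑methylcyclohexane‑1,3‑dione | CC1C(=O)CCCC1=O | starting material
2 | acrolein | C=CC=O | starting material
3 | 3‑(1‑methyl‑2,6‑dioxocyclohexyl)propanal | O=CCCC1(C)C(=O)CCCC1=O | intermediate
4 | 2‑(3,3‑dimethoxypropyl)‑2‑methylcyclohexane‑1,3‑dione | COC(CCC1(C)C(=O)CCCC1=O)OC | intermediate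
5 | (2R,3S)‑2‑(3,3‑dimethoxypropyl)‑3‑hydroxy‑2‑methylcyclohexan‑1‑one | O=C1[C@](C)(CCC(OC)OC)[C@@H](O)CCC1 | intermediate
6 | (2R,4aR,8aS)‑2‑methoxy‑4a‑methyloctahydro‑5H‑chromen‑5‑one (trans‑fused, axial OMe) | O=C1[C@]2(C)CC[C@H](OC)O[C@H]2CCC1 | intermediate
7 | potassium C1=C6 enolate of 6 | [K+].[O-]C=1[C@]2(C)CC[C@H](OC)O[C@H]2CCC=1 | intermediate
8 | (2R,4aR,8aS)‑2‑methoxy‑4a‑methyl‑3,4,4a,7,8,8a‑hexahydro‑2H‑chromen‑5‑yl triflate | FC(F)(F)S(=O)(=O)OC=1[C@]2(C)CC[C@H](OC)O[C@H]2CCC=1 | intermediate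
9 | 2‑methylprop‑2‑en‑1‑ol | C=C(C)CO | starting material
10 | (R)‑2‑methylglycidol | OC[C@]1(C)CO1 | intermediate
11 | (S)‑tert‑butyl[(2‑methyloxiran‑2‑yl)methoxy]diphenylsilane | CC(C)(C)[Si](c3ccccc3)(c4ccccc4)OC[C@]1(C)CO1 | intermediate
12 | γ‑alkoxide dimethylsulfonium betaine from 11 | CC(C)(C)[Si](c3ccccc3)(c4ccccc4)OC[C@@](C)([O-])CC[S+](C)C | intermediate
13 | (S)‑1‑(tert‑butyldiphenylsilyloxy)‑2‑methylbut‑3‑en‑2‑ol | CC(C)(C)[Si](c3ccccc3)(c4ccccc4)OC[C@@](C)(O)C=C | intermediate
14 | (S)‑2‑(TBSO)‑1‑(TBDPSO)‑2‑methylbut‑3‑ene | CC(C)(C)[Si](c3ccccc3)(c4ccccc4)OC[C@@](C)(O[Si](C)(C)C(C)(C)C)C=C | intermediate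
15 | B‑alkyl‑9‑BBN from 14 | CC(C)(C)[Si](c3ccccc3)(c4ccccc4)OC[C@@](C)(O[Si](C)(C)C(C)(C)C)CCB5C6CCCC5CCC6 | intermediate
16 | C1=C6 alkene on the oxane template, C1 bearing the bis‑silylated (S) side chain | CC(C)(C)[Si](c3ccccc3)(c4ccccc4)OC[C@@](C)(O[Si](C)(C)C(C)(C)C)CCC=1[C@]2(C)CC[C@H](OC)O[C@H]2CCC=1 | intermediate
17 | C6α‑BH2 adduct (C1α‑H) | CC(C)(C)[Si](c3ccccc3)(c4ccccc4)OC[C@@](C)(O[Si](C)(C)C(C)(C)C)CC[C@H]1[C@]2(C)CC[C@H](OC)O[C@H]2CC[C@@H]1B | intermediate
18 | C6α‑alcohol, C1β side chain, on the template | CC(C)(C)[Si](c3ccccc3)(c4ccccc4)OC[C@@](C)(O[Si](C)(C)C(C)(C)C)CC[C@H]1[C@]2(C)CC[C@H](OC)O[C@H]2CC[C@@H]1O | intermediate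
19 | C6α‑PMB ether of 18 | CC(C)(C)[Si](c3ccccc3)(c4ccccc4)OC[C@@](C)(O[Si](C)(C)C(C)(C)C)CC[C@H]1[C@]2(C)CC[C@H](OC)O[C@H]2CC[C@@H]1OCc5ccc(OC)cc5 | intermediate
20 | lactol (anomeric mixture) | CC(C)(C)[Si](c3ccccc3)(c4ccccc4)OC[C@@](C)(O[Si](C)(C)C(C)(C)C)CC[C@H]1[C@]2(C)CCC(O)O[C@H]2CC[C@@H]1OCc5ccc(OC)cc5 | intermediate
21 | open form: C2α‑(3‑oxopropyl), C3β‑OH | CC(C)(C)[Si](c3ccccc3)(c4ccccc4)OC[C@@](C)(O[Si](C)(C)C(C)(C)C)CC[C@H]1[C@](C)(CCC=O)[C@@H](O)CC[C@@H]1OCc5ccc(OC)cc5 | intermediate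
22 | C2α‑homoprenyl, C3β‑OH (equatorial), C6α‑OPMB | CC(C)(C)[Si](c3ccccc3)(c4ccccc4)OC[C@@](C)(O[Si](C)(C)C(C)(C)C)CC[C@H]1[C@](C)(CCC=C(C)C)[C@@H](O)CC[C@@H]1OCc5ccc(OC)cc5 | intermediate
23 | C3 ketone | CC(C)(C)[Si](c3ccccc3)(c4ccccc4)OC[C@@](C)(O[Si](C)(C)C(C)(C)C)CC[C@H]1[C@](C)(CCC=C(C)C)C(=O)CC[C@@H]1OCc5ccc(OC)cc5 | intermediate
24 | C3α‑OH (axial) | CC(C)(C)[Si](c3ccccc3)(c4ccccc4)OC[C@@](C)(O[Si](C)(C)C(C)(C)C)CC[C@H]1[C@](C)(CCC=C(C)C)[C@H](O)CC[C@@H]1OCc5ccc(OC)cc5 | intermediate
25 | C3α‑alkoxytriphenylphosphonium bromide | CC(C)(C)[Si](c3ccccc3)(c4ccccc4)OC[C@@](C)(O[Si](C)(C)C(C)(C)C)CC[C@H]1[C@](C)(CCC=C(C)C)[C@H](O[P+](c6ccccc6)(c7ccccc7)c8ccccc8)CC[C@@H]1OCc5ccc(OC)cc5.[Br-] | intermediate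
26 | C3β‑bromide (equatorial), C6α‑OPMB | CC(C)(C)[Si](c3ccccc3)(c4ccccc4)OC[C@@](C)(O[Si](C)(C)C(C)(C)C)CC[C@H]1[C@](C)(CCC=C(C)C)[C@@H](Br)CC[C@@H]1OCc5ccc(OC)cc5 | intermediate
27 | C3β‑bromo C6α‑alcohol | CC(C)(C)[Si](c3ccccc3)(c4ccccc4)OC[C@@](C)(O[Si](C)(C)C(C)(C)C)CC[C@H]1[C@](C)(CCC=C(C)C)[C@@H](Br)CC[C@@H]1O | intermediate
28 | C3β‑bromo C6 ketone | CC(C)(C)[Si](c3ccccc3)(c4ccccc4)OC[C@@](C)(O[Si](C)(C)C(C)(C)C)CC[C@H]1[C@](C)(CCC=C(C)C)[C@@H](Br)CCC1=O | intermediate
29 | C6β‑OH/C6α‑CH3 tertiary alcohol, bis‑silyl ether | CC(C)(C)[Si](c3ccccc3)(c4ccccc4)OC[C@@](C)(O[Si](C)(C)C(C)(C)C)CC[C@H]1[C@](C)(CCC=C(C)C)[C@@H](Br)CC[C@@]1(C)O | intermediate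
30 | triol (side chain CH2CH2C(CH3)(OH)CH2OH) | OC[C@@](C)(O)CC[C@H]1[C@](C)(CCC=C(C)C)[C@@H](Br)CC[C@@]1(C)O | intermediate
31 | α‑hydroxy aldehyde | O=C[C@@](C)(O)CC[C@H]1[C@](C)(CCC=C(C)C)[C@@H](Br)CC[C@@]1(C)O | intermediate
32 | (1R,2S,3S,4S)‑4‑bromo‑2‑[(3S)‑3‑hydroxy‑3‑methylpent‑4‑en‑1‑yl]‑1,3‑dimethyl‑3‑(4‑methylpent‑3‑en‑1‑yl)cyclohexan‑1‑ol | C=C[C@@](C)(O)CC[C@H]1[C@](C)(CCC=C(C)C)[C@@H](Br)CC[C@@]1(C)O | target

## Totals and risks
Total steps: 23. Longest linear sequence: 19 (steps 1–5, then 10–23). The side‑chain branch (steps 6–9) is convergent.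

**Step 17, SN2 at the neopentyl C3.** The risks are E2 elimination to the C3=C4 alkene and a 1,2‑methyl shift from the antiperiplanar C2 methyl group. The fallback sets out from 24 and separates activation from substitution. Treatment with Tf2O and 2,6‑di‑tert‑butylpyridine in CH2Cl2 at −40 °C gives the discrete axial C3α‑triflate F9. This is displaced by Bu4NBr in toluene at −20 °C → rt, so the leaving group meets only naked bromide and no phosphonium or phosphine oxide species. The path comes back to the route at 26.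

**Step 3, selectivity or activity of the ketoreductase on 4.** The fallback sets out from 1 and changes the substrate while keeping the enzyme class.
- Michael addition of 1 to methyl acrylate (cat. DBU, MeCN) gives the diketo ester F1.
- The ketoreductase reduces it to the (1R,2S)‑hydroxy keto ester F2.
- F2 lactonises (cat. CSA, toluene) to the crystalline trans‑fused keto δ‑lactone F3, from which the cis‑fused diastereomer is removed by crystallisation.
- KHMDS/PhNTf2 gives the lactone enol triflate F4.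
- DIBAL at −78 °C gives the lactol enol triflate F5.
- MeOH/PPTS then brings the path back to the route at 8.

**Step 11, sluggish hydroboration of the hindered trisubstituted alkene.** The fallback sets out from 16 and reaches the same alcohol by oxidation followed by reductive deoxygenation.
- Stoichiometric OsO4/pyridine adds from the α face and gives the C1α,C6α‑diol F6.
- Parikh–Doering oxidation of the secondary OH gives the C1α‑hydroxy C6‑ketone F7.
- SmI2/HMPA/MeOH removes the tertiary α‑hydroxyl, and α‑face protonation of the samarium enolate gives the C6 ketone F8 with the side chain β‑equatorial on the rigid template.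
- SmI2–H2O–Et3N reduction gives the equatorial alcohol, and the path comes back to the route at 18.

## Further compounds
F1 | step 3 | methyl 3‑(1‑methyl‑2,6‑dioxocyclohexyl)propanoate | COC(=O)CCC1(C)C(=O)CCCC1=O
F2 | step 3 | methyl 3‑[(1R,2S)‑2‑hydroxy‑1‑methyl‑6‑oxocyclohexyl]propanoate | O=C1[C@](C)(CCC(=O)OC)[C@@H](O)CCC1
F3 | step 3 | trans‑fused keto δ‑lactone (4aR,8aS)‑4a‑methylhexahydro‑2H‑chromene‑2,5‑dione | O=C1[C@]2(C)CCC(=O)O[C@H]2CCC1
F4 | step 3 | C1=C6 enol triflate of the keto lactone | FC(F)(F)S(=O)(=O)OC=1[C@]2(C)CCC(=O)O[C@H]2CCC=1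
F5 | step 3 | lactol enol triflate (anomeric mixture) | FC(F)(F)S(=O)(=O)OC=1[C@]2(C)CCC(O)O[C@H]2CCC=1
F6 | step 11 | C1α,C6α‑diol on the template | CC(C)(C)[Si](c3ccccc3)(c4ccccc4)OC[C@@](C)(O[Si](C)(C)C(C)(C)C)CC[C@@]1(O)[C@]2(C)CC[C@H](OC)O[C@H]2CC[C@@H]1O
F7 | step 11 | C1α‑hydroxy C6‑ketone on the template | CC(C)(C)[Si](c3ccccc3)(c4ccccc4)OC[C@@](C)(O[Si](C)(C)C(C)(C)C)CC[C@@]1(O)[C@]2(C)CC[C@H](OC)O[C@H]2CCC1=O
F8 | step 11 | C6 ketone on the template (C1α‑H, side chain β) | CC(C)(C)[Si](c3ccccc3)(c4ccccc4)OC[C@@](C)(O[Si](C)(C)C(C)(C)C)CC[C@H]1[C@]2(C)CC[C@H](OC)O[C@H]2CCC1=O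
F9 | step 17 | C3α (axial) triflate of 24 | CC(C)(C)[Si](c3ccccc3)(c4ccccc4)OC[C@@](C)(O[Si](C)(C)C(C)(C)C)CC[C@H]1[C@](C)(CCC=C(C)C)[C@H](OS(=O)(=O)C(F)(F)F)CC[C@@H]1OCc5ccc(OC)cc5
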